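A direct plan would buy both benzene rings and close ring C last.
1-(3,4,5-Trimethoxyphenyl)ethan-1-one A1 would be brominated at both free ring positions to the 2,6-dibromo ketone A2.
A2 would be joined by Claisen condensation with methyl 3-hydroxy-4,5-dimethoxybenzoate A3 to the 1,3-diketone A4.
CuBr/NaOMe would then have to form the O1–C8a bond and replace the second bromine by methoxide in one flask, through the 5-bromoflavone A5.
Weak step, the twofold ring bromination: it installs two leaving groups that are both discarded, adds no skeletal complexity, and competes with bromination of the acetyl group.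
Weak step, the one-pot copper-mediated ring closure with methoxylation: it would be an untested tandem on the most advanced intermediate. Ring closure would be left to a race between enolate O-arylation, methoxylation, hydrodebromination and retro-Claisen cleavage by hot methoxide, with a free phenol present.

**Plan of the new route**
The retrosynthesis cuts ring A, not ring C: after the O-methyl groups at C5 and C8 and the benzyl ether, it cuts C4a–C5 (key step) and C8–C8a (the step before). This leads back to dimethyl squarate and a 2-aryl-γ-pyrone, which is cut at C2–C3 and O1–C6 to the ring B ester and 4-methoxybut-3-en-2-one.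
Ring B is bought, ring C is made second, and ring A arises last by thermal ring expansion of a 4-hydroxy-4-pyranonylcyclobutenone.
The enabling feature: ring A has oxygen at C5 and C8 (a hydroquinone pattern) and vicinal methoxy groups at C6 and C7, which is the C4O4 pattern of a squarate ester. Its other two carbons, C4a and C8a, are the C5=C6 enol-ether double bond of ring C, with a removable hydrogen on the carbon that becomes C4a.
No halogen enters the route, no aryl C–O bond is made by coupling, and ring A closes by a pericyclic reaction whose regiochemistry follows from connectivity.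

Key step: step 4

Remark: 1, 3 and 6 are taken as commercial. The target is achiral; the only stereocentres on the route (the carbinol carbon of 8 and C4a of 10) form racemic and are destroyed within step 4.

Step 1
Reactants: 1 methyl 3-hydroxy-4,5-dimethoxybenzoate
Product: 2 methyl 3-(benzyloxy)-4,5-dimethoxybenzoate
Conditions: BnBr (1.1 equiv), K2CO3 (1.5 equiv), DMF, 60 °C
Reagents that add atoms: benzyl bromide, BrCc1ccccc1
Why: Williamson ether synthesis on the only phenol, which must be masked so that it is not methylated together with the two ring A hydroxyls in step 4; no stereocentre is formed.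

Step 2
Reactants: 2 methyl 3-(benzyloxy)-4,5-dimethoxybenzoate, 3 (E)-4-methoxybut-3-en-2-one
Product: 5 2-[3-(benzyloxy)-4,5-dimethoxyphenyl]-4H-pyran-4-one, via diketone 4 (not isolated)
Conditions: LiN(SiMe3)2 (2.5 equiv), 3 (1.2 equiv), THF, −78 °C; then 2, −78 → 25 °C; then TFA, CH2Cl2, 25 °C
Reagents that add atoms: none
Why: Crossed Claisen condensation of the kinetic lithium enolate of 3 (the methyl group is its only enolisable position) with the non-enolisable ester 2 should give the diketonate of 4, and acid should then close the γ-pyrone by 6-endo conjugate addition of the enol oxygen to the β-methoxy enone with loss of methanol; no stereocentre is formed.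

Step 3
Reactants: 5 2-[3-(benzyloxy)-4,5-dimethoxyphenyl]-4H-pyran-4-one, 6 dimethyl squarate (3,4-dimethoxycyclobut-3-ene-1,2-dione)
Product: 8 4-{6-[3-(benzyloxy)-4,5-dimethoxyphenyl]-4-oxo-4H-pyran-2-yl}-4-hydroxy-2,3-dimethoxycyclobut-2-en-1-one, via pyranonylmagnesium chloride 7 (not isolated)
Conditions: TMPMgCl·LiCl (1.2 equiv), THF, −40 °C, 30 min; then 6 (1.3 equiv), −40 → 0 °C; sat. aq. NH4Cl
Reagents that add atoms: none
Why: Proposed new method: deprotonative magnesiation of a free γ-pyrone followed by 1,2-addition to a squarate ester; the hindered amide base should remove the C6 hydrogen, the only vinylic C–H next to the ring oxygen and expected to be the most acidic one (sp2 carbon flanked by O1 and β to the carbonyl), giving the α-oxyalkenylmagnesium 7, which has no β-leaving group and is kept at −40 °C to hold back addition to a second pyrone; 7 should add to one of the two equivalent strained carbonyls of 6 to give the tertiary carbinol 8 as a racemate (the centre is destroyed in step 4); C3 is shielded by the aryl group, and metalation at C5 would not be harmful because ring expansion of that adduct leads to the same hydroquinone 11; the closest known reaction types are the zincation and magnesiation of chromones and β-alkoxy enones with TMP amide bases at a vinylic carbon and the 1,2-addition of alkenyl- and heteroaryl-lithium or -magnesium reagents to squarate esters.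

Step 4
Reactants: 8 4-{6-[3-(benzyloxy)-4,5-dimethoxyphenyl]-4-oxo-4H-pyran-2-yl}-4-hydroxy-2,3-dimethoxycyclobut-2-en-1-one
Product: 12 2-[3-(benzyloxy)-4,5-dimethoxyphenyl]-5,6,7,8-tetramethoxy-4H-chromen-4-one, via dienylketene 9 (not isolated), via cyclohexadienone 10 (not isolated), via hydroquinone 11 (not isolated)
Conditions: degassed PhMe, Ar, 110 °C; then K2CO3 (6 equiv), Me2SO4 (4 equiv), DMF, 60 °C
Reagents that add atoms: dimethyl sulfate, COS(=O)(=O)OC
Why: Thermal ring expansion of a 4-hydroxy-4-alkenylcyclobutenone (Moore rearrangement): conrotatory 4π electrocyclic opening of the strained ring of 8, in which the donor hydroxyl rotates outward and the pyranonyl group therefore inward, should give the (Z)-dienylketene 9 with the ketene held next to the C5=C6 bond of the pyrone. Ring A then closes by a thermal disrotatory 6π electrocyclisation (six-membered ring, new bond from the electrophilic ketene carbon to the nucleophilic α-carbon C5 of the vinylogous ester) to the dienone 10, which as a β-diketone enolises at once to the aromatic hydroquinone 11. The closest known reaction type is the thermolysis of 4-aryl-, 4-heteroaryl- and 4-alkenyl-4-hydroxycyclobutenones made from squarate esters, which gives annulated hydroquinones. No stereocentre survives: the racemic carbinol centre of 8 is lost on ring opening and the sp3 centre of 10 on enolisation. The only selectivities needed are the outward rotation of OH, secured by its donor character, and the site of ring closure, secured because the squarate carbons stay contiguous (O at C5, OMe at C6 and C7, O at C8) and C5 of the pyrone is the only position that can reach the ketene. The oxygen-sensitive 11 is not isolated: both hydroxyls, including the hydrogen-bonded 5-OH, are methylated in the same flask while the benzyl ether keeps the ring B oxygen apart.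

Step 5
Reactants: 12 2-[3-(benzyloxy)-4,5-dimethoxyphenyl]-5,6,7,8-tetramethoxy-4H-chromen-4-one
Product: 13 3'-hydroxy-5,6,7,8,4',5'-hexamethoxyflavone
Conditions: H2 (1 atm), Pd/C (10 wt%), EtOAc/MeOH, 25 °C
Reagents that add atoms: none
Why: Hydrogenolysis of the benzyl aryl ether should free the 3'-hydroxyl, while the C2=C3 bond of the flavone (part of an aromatic pyrone) and the six methyl ethers should be untouched at one atmosphere and room temperature; no stereocentre is formed.

**Compound list**
1 | methyl 3-hydroxy-4,5-dimethoxybenzoate | COC(=O)c1cc(O)c(OC)c(OC)c1 | starting material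
2 | methyl 3-(benzyloxy)-4,5-dimethoxybenzoate | COC(=O)c1cc(OCc2ccccc2)c(OC)c(OC)c1 | intermediate
3 | (E)-4-methoxybut-3-en-2-one | CC(=O)/C=C/OC | starting material
4 | (E)-1-[3-(benzyloxy)-4,5-dimethoxyphenyl]-5-methoxypent-4-ene-1,3-dione | CO/C=C/C(=O)CC(=O)c1cc(OCc2ccccc2)c(OC)c(OC)c1 | intermediate
5 | 2-[3-(benzyloxy)-4,5-dimethoxyphenyl]-4H-pyran-4-one | O=c1ccoc(-c2cc(OCc3ccccc3)c(OC)c(OC)c2)c1 | intermediate
6 | dimethyl squarate (3,4-dimethoxycyclobut-3-ene-1,2-dione) | COC1=C(OC)C(=O)C1=O | starting material
7 | {6-[3-(benzyloxy)-4,5-dimethoxyphenyl]-4-oxo-4H-pyran-2-yl}magnesium chloride | O=c1cc([Mg]Cl)oc(-c2cc(OCc3ccccc3)c(OC)c(OC)c2)c1 | intermediate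
8 | 4-{6-[3-(benzyloxy)-4,5-dimethoxyphenyl]-4-oxo-4H-pyran-2-yl}-4-hydroxy-2,3-dimethoxycyclobut-2-en-1-one (racemic) | COC1=C(OC)C(O)(c2cc(=O)cc(-c3cc(OCc4ccccc4)c(OC)c(OC)c3)o2)C1=O | intermediate
9 | (3Z)-4-{6-[3-(benzyloxy)-4,5-dimethoxyphenyl]-4-oxo-4H-pyran-2-yl}-4-hydroxy-2,3-dimethoxybuta-1,3-dien-1-one | O=C=C(OC)/C(OC)=C(/O)c1cc(=O)cc(-c2cc(OCc3ccccc3)c(OC)c(OC)c2)o1 | intermediate
10 | 2-[3-(benzyloxy)-4,5-dimethoxyphenyl]-8-hydroxy-6,7-dimethoxy-4H-chromene-4,5(4aH)-dione (racemic) | O=C1C=C(c2cc(OCc3ccccc3)c(OC)c(OC)c2)OC2=C(O)C(OC)=C(OC)C(=O)C12 | intermediate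
11 | 2-[3-(benzyloxy)-4,5-dimethoxyphenyl]-5,8-dihydroxy-6,7-dimethoxy-4H-chromen-4-one | O=c1cc(-c2cc(OCc3ccccc3)c(OC)c(OC)c2)oc2c(O)c(OC)c(OC)c(O)c12 | intermediate
12 | 2-[3-(benzyloxy)-4,5-dimethoxyphenyl]-5,6,7,8-tetramethoxy-4H-chromen-4-one | O=c1cc(-c2cc(OCc3ccccc3)c(OC)c(OC)c2)oc2c(OC)c(OC)c(OC)c(OC)c12 | intermediate
13 | 3'-hydroxy-5,6,7,8,4',5'-hexamethoxyflavone | COc1cc(-c2cc(=O)c3c(OC)c(OC)c(OC)c(OC)c3o2)cc(O)c1OC | target

Total step count: 5. Longest linear sequence: 5 steps (1 → 2 → 5 → 8 → 12 → 13).

**Steps most likely to fail**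

Step 3 (proposed method). The base may deprotonate C3 instead of C6, the metalated pyrone may fragment or add to unreacted 5 before it is trapped, or the reagent may add to 6 in a conjugate sense with loss of methoxide. The fallback uses known chemistry and buys ring A instead of building it. Setting out from ester 2, Claisen condensation with the dianion of 1-(2-hydroxy-3,4,5,6-tetramethoxyphenyl)ethan-1-one F1 (LiN(SiMe3)2, THF, −78 → 0 °C) would give 1-[3-(benzyloxy)-4,5-dimethoxyphenyl]-3-(2-hydroxy-3,4,5,6-tetramethoxyphenyl)propane-1,3-dione F2. Acid-catalysed cyclodehydration (H2SO4, AcOH, 100 °C) would then return to the route at 12.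

Step 4. The hydroxyl group may rotate inward on ring opening so that the ketene is trapped as a lactone, the hydroquinone may be oxidised by traces of air before it is methylated, or methylation of the hydrogen-bonded 5-hydroxyl may stay incomplete. The fallback sets out from 8. O-methylation of the carbinol (MeI, Ag2O, K2CO3, MeCN, 25 °C) would give 4-{6-[3-(benzyloxy)-4,5-dimethoxyphenyl]-4-oxo-4H-pyran-2-yl}-2,3,4-trimethoxycyclobut-2-en-1-one F3, whose ether oxygen cannot lactonise. Thermolysis (PhMe, 110 °C) would then give the air-stable monophenol 2-[3-(benzyloxy)-4,5-dimethoxyphenyl]-5-hydroxy-6,7,8-trimethoxy-4H-chromen-4-one F4. This would be isolated and methylated separately (Me2SO4, K2CO3, acetone, reflux) to return at 12.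

Step 2. The enolate of 3 may condense with itself, or acylation by the electron-rich ester may be slow or take place on oxygen. The fallback builds ring C by cycloaddition. Setting out from 2, reduction (iBu2AlH, CH2Cl2, −78 °C) would give 3-(benzyloxy)-4,5-dimethoxybenzaldehyde F5. Hetero-Diels–Alder reaction with trans-1-methoxy-3-(trimethylsilyloxy)buta-1,3-diene (BF3·OEt2, CH2Cl2, −78 °C; then TFA) would give racemic 2-[3-(benzyloxy)-4,5-dimethoxyphenyl]-2,3-dihydro-4H-pyran-4-one F6. Dehydrogenation (DDQ, dioxane, 100 °C) would return to the route at 5.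

**Further compounds**
F1 | step 3 | 1-(2-hydroxy-3,4,5,6-tetramethoxyphenyl)ethan-1-one | CC(=O)c1c(O)c(OC)c(OC)c(OC)c1OC
F2 | step 3 | 1-[3-(benzyloxy)-4,5-dimethoxyphenyl]-3-(2-hydroxy-3,4,5,6-tetramethoxyphenyl)propane-1,3-dione | O=C(CC(=O)c1cc(OCc2ccccc2)c(OC)c(OC)c1)c1c(O)c(OC)c(OC)c(OC)c1OC
F3 | step 4 | 4-{6-[3-(benzyloxy)-4,5-dimethoxyphenyl]-4-oxo-4H-pyran-2-yl}-2,3,4-trimethoxycyclobut-2-en-1-one (racemic) | COC1=C(OC)C(OC)(c2cc(=O)cc(-c3cc(OCc4ccccc4)c(OC)c(OC)c3)o2)C1=O
F4 | step 4 | 2-[3-(benzyloxy)-4,5-dimethoxyphenyl]-5-hydroxy-6,7,8-trimethoxy-4H-chromen-4-one | O=c1cc(-c2cc(OCc3ccccc3)c(OC)c(OC)c2)oc2c(OC)c(OC)c(OC)c(O)c12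
F5 | step 2 | 3-(benzyloxy)-4,5-dimethoxybenzaldehyde | O=Cc1cc(OCc2ccccc2)c(OC)c(OC)c1
F6 | step 2 | 2-[3-(benzyloxy)-4,5-dimethoxyphenyl]-2,3-dihydro-4H-pyran-4-one (racemic) | O=C1C=COC(c2cc(OCc3ccccc3)c(OC)c(OC)c2)C1
A1 | direct plan | 1-(3,4,5-trimethoxyphenyl)ethan-1-one | CC(=O)c1cc(OC)c(OC)c(OC)c1
A2 | direct plan | 1-(2,6-dibromo-3,4,5-trimethoxyphenyl)ethan-1-one | CC(=O)c1c(Br)c(OC)c(OC)c(OC)c1Br
A3 | direct plan | methyl 3-hydroxy-4,5-dimethoxybenzoate | COC(=O)c1cc(O)c(OC)c(OC)c1
A4 | direct plan | 1-(2,6-dibromo-3,4,5-trimethoxyphenyl)-3-(3-hydroxy-4,5-dimethoxyphenyl)propane-1,3-dione | O=C(CC(=O)c1cc(O)c(OC)c(OC)c1)c1c(Br)c(OC)c(OC)c(OC)c1Br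
A5 | direct plan | 5-bromo-2-(3-hydroxy-4,5-dimethoxyphenyl)-6,7,8-trimethoxy-4H-chromen-4-one | COc1cc(-c2cc(=O)c3c(Br)c(OC)c(OC)c(OC)c3o2)cc(O)c1OC
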